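- I wanted to know which flask holds the most target at the end, and how much target each flask holds.

| flask | starting material | second substrate | partner | precatalyst | temperature | remark | time |
|---|---|---|---|---|---|---|---|
| maple | 0.010 M | 1 equiv | 1.2 equiv | 5 mol% | −5 °C | run made earlier |  |
| oak | 0.010 M | 0.50 equiv | 1.2 equiv | 5 mol% | 6 °C | run made earlier |  |
| cedar | 0.010 M | 0.75 equiv | 1.2 equiv | 5 mol% | −5 °C | run made earlier |  |
| birch | 0.020 M | 1 equiv | 1.2 equiv | 5 mol% | 6 °C | run made earlier |  |
| winter | 0.010 M | 1.00 equiv | 1.20 equiv | 5 mol% | 0 °C | everything together at the start | 5.0 min |
| dusk | 0.010 M | 1.00 equiv (fed, over 20 s) | 1.20 equiv | 5 mol% | 0 °C | all else is in the flask from the start; the feed brings no volume worth counting | 5.0 min |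
| midnight | 0.010 M | 1.00 equiv | 1.20 equiv (fed, over 3.0 min) | 5 mol% | 0 °C | all else is in the flask from the start; the feed brings no volume worth counting | 5.0 min |
| noon | 0.010 M | 1.00 equiv | 1.20 equiv (fed, over 3.0 min) | 5 mol% |  | the addition at −40 °C, then warmed to 0 °C; the feed brings no volume worth counting | 5.0 min |
| spring | 0.010 M | 1.00 equiv (in portions, 3, over 3.0 min) | 1.20 equiv | 5 mol% | 0 °C | first portion at the start, last at 3.0 min | 5.0 min |

| run | time / min | target / % | starting material / % |
|---|---|---|---|
| maple | 1.33 | 30 | 68 |
| maple | 2.50 | 42 | 59 |
| maple | 4.00 | 41 | 62 |
| maple | 5.00 | 34 | 60 |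
| oak | 0.833 | 50 | 48 |
| oak | 2.00 | 54 | 44 |
| oak | 4.00 | 48 | 48 |
| oak | 6.00 | 50 | 50 |
| cedar | 0.833 | 21 | 80 |
| cedar | 2.00 | 40 | 59 |
| cedar | 4.00 | 38 | 59 |
| cedar | 6.00 | 35 | 61 |
| birch | 0.833 | 59 | 38 |
| birch | 2.00 | 52 | 46 |
| birch | 4.00 | 42 | 56 |
| birch | 6.00 | 38 | 62 |

(scatter of a reading: 1.5 percentage points)

- the analysis behind the earlier runs scatters by 1.5 percentage points, standard deviation
- steps that have been proposed: second substrate + free catalyst <-> catalyst intermediate B; partner + catalyst intermediate B -> free catalyst + second product; precatalyst -> free catalyst; partner + catalyst intermediate A <-> free catalyst + target; starting material + free catalyst <-> catalyst intermediate A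

1. which flask leads in amount of target, in percent of the starting material charged ("all alike" within 1.5 percentage points) (winter / dusk / midnight / noon / spring / all alike)
2. how much target is there at the end, in percent of the starting material charged: winter
3. how much target is there at the end, in percent of the starting material charged: dusk
4. how much target is there at the end, in percent of the starting material charged: midnight
5. how much target is there at the end, in percent of the starting material charged: noon
6. how much target is there at the end, in percent of the starting material charged: spring

- The bench rule says that a small excess of partner over the starting material, here 1.20 equiv, carries the charge through to target, so it promised complete conversion in winter.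
- But the proposed steps give partner a second use: second substrate binds the catalyst as catalyst intermediate B, and partner turns that into second product, one partner for each second substrate. The second substrate therefore has a claim on 83.3% of the partner charged.
- So I reckoned with the spare partner, the partner charged minus the second substrate charged, as a fraction of the starting material charged, which here is 20.0%.
- Once the second substrate has gone, spare partner is the limiting reagent for lasting target, and target above that line is only on loan. The bench rule stops where the spare falls short of the starting material charge, and here it does.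
- The readings fit this picture. Oak has a spare of 70.0%, and its target read 54% at 2.00 min and 50% at 6.00 min, both below its line.
- Birch has a spare of 20.0%, and its target fell from 59% at 0.833 min to 38% at 6.00 min, still above its line.
- Birch was warmer than the new flasks and more concentrated, yet it had not come down to its line. So I expected winter, dusk, midnight, noon and spring all to stand above the spare at 5.0 min.
- I put noon in the lead, because its addition runs at −40 °C and leaves 2.00 min at 0 °C, less time for the loan to be repaid than the 5.0 min of winter.
- The forecast also named noon, with 33% for winter, 33% for dusk, 17% for midnight, 44% for noon and 37% for spring, and said of midnight that “partner is starved and the drain wins”, which puts midnight under my line where I had it above.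
- The flasks gave 36.9% in winter, 37.1% in dusk, 41.1% in midnight, 45.4% in noon and 40.9% in spring, so noon leads.

    second substrate + free catalyst ⇌ catalyst intermediate B (K = 310 M⁻¹, k = 2500 M⁻¹ s⁻¹, Ea = 37.0 kJ mol⁻¹, ΔH = −40.0 kJ mol⁻¹)
    partner + catalyst intermediate B → free catalyst + second product (k = 29.0 M⁻¹ s⁻¹, Ea = 43.0 kJ mol⁻¹)
    precatalyst → free catalyst (k = 0.0400 s⁻¹, Ea = 78.0 kJ mol⁻¹)
    partner + catalyst intermediate A ⇌ free catalyst + target (K = 0.360, k = 58.0 M⁻¹ s⁻¹, Ea = 39.0 kJ mol⁻¹, ΔH = 34.0 kJ mol⁻¹)
    starting material + free catalyst ⇌ catalyst intermediate A (K = 580 M⁻¹, k = 850 M⁻¹ s⁻¹, Ea = 35.0 kJ mol⁻¹, ΔH = 0 kJ mol⁻¹)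
    (constants at 0 °C)

- Noon stood above its spare with 65.2% of its second substrate still there at 5.00 min, and left until 50.0 min it came down to 15.0%. The neighbouring flask is noon with 4.80 equiv of partner, which makes the spare 380% of the starting material charged, beyond the whole charge. That flask held 84.3% of target at 5.00 min, with 0.626% of its second substrate and 61.8% of its partner left.

Readings and results come from a simulation with made-up constants.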